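## Analysis of the target

Compound 20 is the 3,4,5-tri-O-galloyl ester of (−)-quinic acid. It has one cyclohexane ring with a quaternary C1 (free tertiary hydroxyl and free carboxyl), methylene groups at C2 and C6, and three contiguous acyloxy carbons C3, C4 and C5. The four stereocentres are related as follows: O1, O3 and O4 lie on one face of the ring and O5 on the other, so C3/C4 are cis, C4/C5 are trans, and the carboxyl is cis to O5 (C3 and C5 are both R). The sensitive groups are the nine free phenols of the pyrogallol rings (air- and base-sensitive), the three aryl esters (prone to migration and cleavage under base) and the α-hydroxy acid. The last step therefore has to be neutral, which points to benzyl ethers and a benzyl ester removed by hydrogenolysis. The difficulties are the absolute configuration of the quaternary carbinol C1, which is insulated from the other centres by two methylenes, and the need to tell the cis oxygen pair (O3/O4) from the trans pair (O4/O5). A further difficulty is the tendency of the carboxyl to lactonise onto any hydroxyl it can reach. The strategy rests on one feature: C4 and C5 are adjacent, trans-dioxygenated carbons lying between the C3 carbinol and the C6 methylene. This is the pattern left by anti opening, at C5, of a C4–C5 epoxide that sits cis to O3. That epoxide comes from a C4=C5 alkene, and the C4=C5 bond is the one a ring-closing metathesis makes between a vinyl group on C3 and an allyl group on C1.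

## Retrosynthetic reasoning

Ring atoms are numbered as in quinic acid throughout.

**20 ⇒ 19.** All ten O–benzyl bonds (nine aryl ethers and the ester at C1) are cut together. The forward reaction is a single neutral hydrogenolysis, which the aryl esters and the free tertiary hydroxyl tolerate.

**19 ⇒ 18 + 17.** The ester C–O bonds at O3 and O4 are cut. Forward, the cis-diol of 18 is acylated twice with acid 17 under carbodiimide activation. The tertiary O1, fully substituted and α to an ester, is not acylated under these conditions, so it needs no protecting group. Because all three secondary oxygens end with the same acyl group, acyl migration between them is of no consequence.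

**18 ⇒ 16 + 17.** The C5–O bond is cut. Forward, the carboxylate of 17 opens epoxide 16 at C5 with inversion. C5 is chosen rather than C4 because it is the carbon remote from the C3 carbinol (inductively favoured, and the position favoured in titanium-mediated openings of 2,3-epoxy alcohols). Attack there also corresponds to the trans-diaxial mode of the half-chair with O3 pseudo-equatorial. The step sets O5 trans to O4 and leaves O4 cis to O3, which is the quinate pattern.

**16 ⇒ 15.** The epoxide oxygen is removed to give cyclohexenediol 15. Forward, a peracid is steered to the alkene face that carries both the allylic C3 hydroxyl and the cis homoallylic C1 hydroxyl.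

**15 ⇒ 14.** The benzyl ester and the two free hydroxyls of 15 are traced back to the spiro dioxolanone acetate 14. An open-chain 2,4-dihydroxy ester would have its C3 hydroxyl γ to the ester carbonyl and would close to a five-membered lactone. For that reason the carboxyl and O1 stay locked in the tert-butyl dioxolanone and O3 stays acetylated until the ring exists. In 14 the carboxyl carbon is trans to O3 on the ring and cannot reach it. One alkoxide treatment then opens the dioxolanone to the benzyl ester and removes the acetate.

**14 ⇒ 13.** The C4=C5 bond is cut, which opens the carbocycle to diene 13 with an allyl group on C1 and a vinyl carbinol arm. This is the key disconnection. It removes the only ring and leaves two stereocentres (C1, C3) that can be made independently in an open chain. Forward, a ruthenium alkylidene has to close a six-membered ring from a 1,7-diene without disturbing either centre.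

**13 ⇒ 12 ⇒ 11 ⇒ 10.** The vinyl group is taken back to an ethynyl group (semihydrogenation forward), the terminal alkyne to its silyl derivative, and the acetate to the free propargylic alcohol 10. These are functional-group changes only. They are accepted because they allow C3 to be set at an alkynyl ketone.

**10 ⇒ 9.** The C3–H bond is cut, giving ynone 9. An enone was not used here. A terminal vinyl group and a methylene attached to a quaternary carbon are too similar in size for a chiral reducing agent to distinguish dependably. A silyl alkynyl ketone, by contrast, belongs to the best substrate class for asymmetric transfer hydrogenation, where the catalyst alone decides the configuration.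

**9 ⇒ 6 + 7.** The C3–C4 bond is cut between the acyl carbon and the alkyne. Forward, acid 6 is activated as chloride 8 and coupled with alkyne 7 under palladium/copper catalysis. These conditions leave the dioxolanone untouched, unlike strongly nucleophilic organometallics.

**6 ⇒ 3 + 4.** The C1–C6 bond is cut. Forward, dianion 5 of dioxolanone 3 is allylated. The tert-butyl group on the acetal carbon, the only stereocentre left in the enolate, sends allyl bromide 4 to the opposite face, so allyl replaces hydrogen with retention.

**3 ⇒ 1 + 2.** The acetal C–O bonds are cut, giving (R)-malic acid 1 and pivalaldehyde 2. The chiral pool supplies the absolute configuration of C1, which is the centre hardest to create by any catalytic method.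

## Alternatives that were turned down

**Alternative 1:** Here the C1–O and C4–O bonds are disconnected together as a 1,4-dioxygen bridge. The precursor is the silyloxy diene A1, and singlet oxygen would add across C1 and C4, anti to the C5 silyl ether, to give the endoperoxide A2.
- In favour: two C–O bonds, including the tertiary one, form in one metal-free step. O1 and O4 are cis by construction and trans to O5. On bonds formed per step this is stronger than a metathesis that makes only a C=C bond.
- Against: A1 carries its C5 oxygen β to an enol ether and is one elimination away from an aromatic phenol. Its ester-bearing terminus is electron-poor, while its silyl enol ether terminus invites ene-type and [2+2] reactions of singlet oxygen instead of the cycloaddition.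
- Against: after O–O cleavage, A2 leaves a C3 carbonyl flanked by an α-hydroxyl (C4) and a β-hydroxyl (C1). Such a system is prone to retro-aldol cleavage and dehydration, and it still has to be reduced cis to O4.
- Against: the C5 centre of A1 needs its own enantioselective origin.
- Comparison: the chosen route is longer per oxygen installed. In return, every intermediate is a stable ester or acetal, C1 comes from 1, C3 from a catalyst, and C4/C5 from a directed epoxidation with anti opening, each by an independent and well-known control element.

**Alternative 2:** Here the C2–C3 bond is cut. The precursor is aldehyde A3, with a trans acetonide across O4/O5 and a 2-methylallyl arm. A Lewis acid would promote a type 2 carbonyl-ene reaction in which the alkene terminus attacks the aldehyde while an allylic methyl hydrogen passes to oxygen, giving the methylenecyclohexanol A4 with an axial C3 hydroxyl cis to O4.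
- In favour: the trans C4/C5 diol comes from a chiral pool and no epoxide regiochemistry has to be trusted. On that point it is stronger than the chosen route. The ring and C3 are also formed together.
- Against: A4 still lacks the quaternary centre. The exocyclic methylene must be turned into C(OH)CO2H by a face-selective dihydroxylation and two oxidations, at a carbon remote from any directing group, so the hardest stereocentre is made last and with the least control.
- Against: the trans-fused acetonide is strained, and a protecting-group exchange is needed before three identical acyl groups can be attached.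
- Comparison: the chosen strategy fixes C1 first, from 1, and lets the later centres follow from it and from a catalyst.

**Alternative 3:** Here the C5–O and C4–Br bonds of a bicyclic lactone are cut back to the Diels–Alder acid A5. A bromonium ion would be opened by the carboxylate at C5 to give the bromolactone A6, with bromine trans on C4.
- In favour: it is the shortest and cheapest entry to the carbocycle. The rigid lactone fixes the cis relation of carboxyl and O5 and would direct later chemistry at C3/C4 to the exo face. On step economy and on relative stereocontrol it is stronger than the chosen route.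
- Against: A5 is not symmetric. C1 is a stereocentre, because one ring arm reaches the alkene after one methylene and the other after two, and the two alkene carbons are constitutionally different. The lactonisation therefore cannot desymmetrise anything. It converts racemic A5 into racemic A6, and the absolute configuration would need a resolution or an asymmetric cycloaddition.
- Against: A6 has bromine where O4 must sit, lacks O3, ties up O5 in the lactone and carries an acetate on O1. Elimination, cis-dihydroxylation, lactone opening and acetate exchange would all precede the acylations.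
- Comparison: the chosen route is longer, but it gives a single enantiomer without resolution and arrives at the diol stage with the final protecting pattern (benzyl ester, free O1) already in place.

Key step: step 8

## Route

Assumption: acid 17 and alkyne 7 are taken as purchasable; a two-stage one-pot operation is counted as one step, and ring positions in descriptive names follow quinic acid numbering.

**Step 1**
Reactants: 1 (R)-malic acid; 2 pivalaldehyde
Product: 3 [(2R,4R)-2-tert-butyl-5-oxo-1,3-dioxolan-4-yl]acetic acid (cis isomer)
Conditions: p-TsOH·H2O (cat.), H2SO4 (cat.), pentane, reflux, Dean–Stark; recrystallisation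
Reagents that add atoms: none
Why: Acid-catalysed acetalisation of the α-hydroxy acid unit; the five-membered dioxolanone is preferred over the six-membered alternative, and the cis isomer (tert-butyl and CH2CO2H on the same face) is the thermodynamic product, purified by crystallisation. The acetal centre is set by the existing carbinol centre of 1.

**Step 2**
Reactants: 3 [(2R,4R)-2-tert-butyl-5-oxo-1,3-dioxolan-4-yl]acetic acid; 4 allyl bromide
Product: 6 [(2R,4R)-2-tert-butyl-5-oxo-4-(prop-2-en-1-yl)-1,3-dioxolan-4-yl]acetic acid, via dilithium enolate carboxylate 5 (not isolated)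
Conditions: LiN(SiMe3)2 (2.2 equiv), THF, −78 °C; then 4, −78 → −20 °C; aq. HCl
Reagents that add atoms: none
Why: Enolate alkylation with self-regeneration of the stereocentre: in planar dianion 5 the acetal carbon is the only stereocentre, and allyl bromide approaches anti to its tert-butyl group, so allyl replaces hydrogen with retention and the quaternary centre (future C1) should form as the R isomer.

**Step 3**
Reactants: 6 [(2R,4R)-2-tert-butyl-5-oxo-4-(prop-2-en-1-yl)-1,3-dioxolan-4-yl]acetic acid; 7 (trimethylsilyl)acetylene
Product: 9 (2R,5R)-2-tert-butyl-5-[2-oxo-4-(trimethylsilyl)but-3-yn-1-yl]-5-(prop-2-en-1-yl)-1,3-dioxolan-4-one, via acid chloride 8 (not isolated)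
Conditions: (COCl)2, DMF (cat.), CH2Cl2, 0 °C → rt, evaporate; then 7, PdCl2(PPh3)2 (2 mol %), CuI (4 mol %), Et3N (1.2 equiv), THF, rt
Reagents that add atoms: oxalyl chloride, ClC(=O)C(=O)Cl (supplies the chlorine of 8 only; none of its atoms remain in 9)
Why: Acid chloride formation followed by acyl Sonogashira coupling (oxidative addition of the C–Cl bond to zerovalent palladium, transfer of the copper acetylide, reductive elimination); the conditions are non-nucleophilic, so the dioxolanone carbonyl and both stereocentres are untouched.

**Step 4**
Reactants: 9 (2R,5R)-2-tert-butyl-5-[2-oxo-4-(trimethylsilyl)but-3-yn-1-yl]-5-(prop-2-en-1-yl)-1,3-dioxolan-4-one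
Product: 10 (2R,5R)-2-tert-butyl-5-[(2R)-2-hydroxy-4-(trimethylsilyl)but-3-yn-1-yl]-5-(prop-2-en-1-yl)-1,3-dioxolan-4-one
Conditions: Ru[(R,R)-TsNCHPhCHPhNH](p-cymene) (2 mol %, from RuCl[(R,R)-TsDPEN](p-cymene) and KOH), i-PrOH, rt
Reagents that add atoms: none
Why: Noyori-type asymmetric transfer hydrogenation of an α,β-acetylenic ketone under base-free conditions; hydride and proton are delivered together from the chiral Ru–H/N–H unit with the alkynyl group in the place normally taken by an aryl group, so the (R,R) catalyst is expected to set C3 as R under reagent control. The allyl group and the dioxolanone are inert to the catalyst.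

**Step 5**
Reactants: 10 (2R,5R)-2-tert-butyl-5-[(2R)-2-hydroxy-4-(trimethylsilyl)but-3-yn-1-yl]-5-(prop-2-en-1-yl)-1,3-dioxolan-4-one
Product: 11 (2R)-1-[(2R,4R)-2-tert-butyl-5-oxo-4-(prop-2-en-1-yl)-1,3-dioxolan-4-yl]-4-(trimethylsilyl)but-3-yn-2-yl acetate
Conditions: Ac2O, pyridine, DMAP (cat.), CH2Cl2, 0 °C
Reagents that add atoms: acetic anhydride, CC(=O)OC(C)=O
Why: DMAP-catalysed acetylation; it masks the γ-hydroxyl so that it cannot attack the dioxolanone carbonyl to form a γ-lactone, and it later prevents ruthenium-hydride isomerisation of the allylic alcohol. No stereocentre is involved.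

**Step 6**
Reactants: 11 (2R)-1-[(2R,4R)-2-tert-butyl-5-oxo-4-(prop-2-en-1-yl)-1,3-dioxolan-4-yl]-4-(trimethylsilyl)but-3-yn-2-yl acetate
Product: 12 (2R)-1-[(2R,4R)-2-tert-butyl-5-oxo-4-(prop-2-en-1-yl)-1,3-dioxolan-4-yl]but-3-yn-2-yl acetate
Conditions: Bu4NF, AcOH (1 : 1.2), THF, 0 °C
Reagents that add atoms: none
Why: Fluoride-induced protodesilylation of the alkynylsilane; the acetic acid buffer protonates the acetylide and keeps the medium non-basic, so the acetate and the dioxolanone should survive.

**Step 7**
Reactants: 12 (2R)-1-[(2R,4R)-2-tert-butyl-5-oxo-4-(prop-2-en-1-yl)-1,3-dioxolan-4-yl]but-3-yn-2-yl acetate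
Product: 13 (2R)-1-[(2R,4R)-2-tert-butyl-5-oxo-4-(prop-2-en-1-yl)-1,3-dioxolan-4-yl]but-3-en-2-yl acetate
Conditions: H2 (1 atm), Pd/CaCO3–Pb(OAc)2 (Lindlar catalyst), quinoline, EtOAc, rt; stopped after 1 equiv H2
Reagents that add atoms: none
Why: Lindlar semihydrogenation; the alkyne binds to the poisoned palladium surface far more strongly than the isolated allyl alkene, so reduction should stop at the vinyl group when hydrogen uptake is limited to one equivalent.

**Step 8**
Reactants: 13 (2R)-1-[(2R,4R)-2-tert-butyl-5-oxo-4-(prop-2-en-1-yl)-1,3-dioxolan-4-yl]but-3-en-2-yl acetate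
Product: 14 (2R,5R,7R)-2-tert-butyl-4-oxo-1,3-dioxaspiro[4.5]dec-8-en-7-yl acetate (spiro carbon = quinate C1, acetoxy carbon = C3, alkene = C4=C5)
Conditions: second-generation Grubbs catalyst RuCl2(=CHPh)(PCy3)(H2IMes) (3 mol %), CH2Cl2 (0.01 M), 40 °C, argon sweep
Reagents that add atoms: none
Why: Ring-closing olefin metathesis by the Chauvin mechanism. The ruthenium benzylidene should exchange first with the unhindered allyl terminus, since the vinyl group is slowed by its allylic acetate, placing the alkylidene on C5. This alkylidene adds [2+2] across the tethered vinyl group to give a ruthenacyclobutane, and cycloreversion forms C4=C5 and a ruthenium methylidene, the two lost carbons leaving as ethylene. The ring closed is the six-membered carbocycle, formed by intramolecular alkylidene–alkene metathesis of a 1,7-diene, and the ring size imposes the cis alkene. No stereocentre is created, and C1, C3 and the acetal carbon are remote from the reacting carbons and are retained. The selectivity needed is ring closure over oligomerisation and over double-bond migration; the fully substituted spiro carbon (gem-disubstituent effect) brings the two arms together, dilution and removal of ethylene favour cyclisation, and the acetate keeps the allylic oxygen from feeding a ruthenium-hydride isomerisation. The closest known reaction type is the ring-closing metathesis of 1,7-dienes with allylic oxygen substituents to cyclohexenol derivatives using this catalyst.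

**Step 9**
Reactants: 14 (2R,5R,7R)-2-tert-butyl-4-oxo-1,3-dioxaspiro[4.5]dec-8-en-7-yl acetate
Product: 15 benzyl (1R,3R)-1,3-dihydroxycyclohex-4-ene-1-carboxylate (quinate numbering; the two hydroxyls cis)
Conditions: BnOH (10 equiv), BnONa (0.3 equiv, from NaH), THF, 0 °C → rt; aq. NH4Cl
Reagents that add atoms: benzyl alcohol, OCc1ccccc1
Why: Alkoxide transesterification: benzyl alkoxide adds to the acylal carbonyl, the ring-opened hemiacetal alkoxide loses pivalaldehyde to free the tertiary hydroxyl, and the same alkoxide removes the acetate. On the ring the ester is trans to O3, so no lactone can form, and no stereocentre is touched.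

**Step 10**
Reactants: 15 benzyl (1R,3R)-1,3-dihydroxycyclohex-4-ene-1-carboxylate
Product: 16 benzyl (1S,3R,4R,5S)-4,5-epoxy-1,3-dihydroxycyclohexane-1-carboxylate (quinate numbering; epoxide oxygen cis to both hydroxyls)
Conditions: m-CPBA, CH2Cl2, 0 °C → rt
Reagents that add atoms: 3-chloroperoxybenzoic acid, OOC(=O)c1cccc(Cl)c1
Why: Henbest hydroxyl-directed epoxidation; the peracid is hydrogen-bonded to the allylic C3 hydroxyl, reinforced by the cis homoallylic C1 hydroxyl, and should deliver oxygen to the alkene face syn to both, which sets C4 and C5.

**Step 11**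
Reactants: 16 benzyl (1S,3R,4R,5S)-4,5-epoxy-1,3-dihydroxycyclohexane-1-carboxylate; 17 3,4,5-tris(benzyloxy)benzoic acid
Product: 18 benzyl 5-O-[3,4,5-tris(benzyloxy)benzoyl]quinate (benzyl 1,3,4-trihydroxy-5-{[3,4,5-tris(benzyloxy)benzoyl]oxy}cyclohexane-1-carboxylate; hydroxyls at C1, C3, C4 cis, acyloxy at C5 trans to them)
Conditions: 17 (1.5 equiv), Ti(OiPr)4 (2 equiv), CH2Cl2, rt; aq. tartaric acid
Reagents that add atoms: none
Why: Titanium-mediated opening of a 2,3-epoxy alcohol by a carboxylic acid; titanium binds the C3 alkoxide and the epoxide oxygen, and the carboxylate attacks the distal carbon C5 from the opposite face (SN2, inversion), which is also the trans-diaxial mode of the half-chair with O3 pseudo-equatorial. O5 should therefore end trans to O4, while O4 keeps the epoxide configuration, cis to O3.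

**Step 12**
Reactants: 18 benzyl 5-O-[3,4,5-tris(benzyloxy)benzoyl]quinate; 17 3,4,5-tris(benzyloxy)benzoic acid
Product: 19 benzyl 3,4,5-tris-O-[3,4,5-tris(benzyloxy)benzoyl]quinate (tertiary C1 hydroxyl free)
Conditions: 17 (3 equiv), EDC·HCl (3.5 equiv), DMAP (1 equiv), CH2Cl2, rt
Reagents that add atoms: none
Why: Steglich esterification of the two secondary hydroxyls through the acylpyridinium; the tertiary hydroxyl at C1, fully substituted and α to an ester, should not compete, and any acyl migration among O3, O4 and O5 is degenerate because all three carry the same group.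

**Step 13**
Reactants: 19 benzyl 3,4,5-tris-O-[3,4,5-tris(benzyloxy)benzoyl]quinate
Product: 20 3,4,5-tri-O-galloyl-(−)-quinic acid (1-hydroxy-3,4,5-tris(3,4,5-trihydroxybenzoyloxy)cyclohexane-1-carboxylic acid; O1, O3, O4 cis, O5 trans; 3R,5R)
Conditions: H2 (1 atm), Pd/C (10 %), THF–MeOH, rt
Reagents that add atoms: none
Why: Catalytic hydrogenolysis of nine benzyl aryl ethers and the benzyl ester under neutral conditions; aryl esters, the tertiary alcohol and all stereocentres are unaffected.

## Compound list

1 | (R)-malic acid | OC(=O)C[C@@H](O)C(=O)O | starting material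
2 | pivalaldehyde | CC(C)(C)C=O | starting material
3 | [(2R,4R)-2-tert-butyl-5-oxo-1,3-dioxolan-4-yl]acetic acid | CC(C)(C)[C@@H]1O[C@H](CC(=O)O)C(=O)O1 | intermediate
4 | allyl bromide | C=CCBr | starting material
5 | dilithium enolate carboxylate of 3 | CC(C)(C)[C@@H]1OC(CC(=O)[O-])=C([O-])O1.[Li+].[Li+] | intermediate
6 | [(2R,4R)-2-tert-butyl-5-oxo-4-(prop-2-en-1-yl)-1,3-dioxolan-4-yl]acetic acid | CC(C)(C)[C@@H]1O[C@](CC=C)(CC(=O)O)C(=O)O1 | intermediate
7 | (trimethylsilyl)acetylene | C#C[Si](C)(C)C | starting material
8 | [(2R,4R)-2-tert-butyl-5-oxo-4-(prop-2-en-1-yl)-1,3-dioxolan-4-yl]acetyl chloride | CC(C)(C)[C@@H]1O[C@](CC=C)(CC(=O)Cl)C(=O)O1 | intermediate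
9 | (2R,5R)-2-tert-butyl-5-[2-oxo-4-(trimethylsilyl)but-3-yn-1-yl]-5-(prop-2-en-1-yl)-1,3-dioxolan-4-one | CC(C)(C)[C@@H]1O[C@](CC=C)(CC(=O)C#C[Si](C)(C)C)C(=O)O1 | intermediate
10 | (2R,5R)-2-tert-butyl-5-[(2R)-2-hydroxy-4-(trimethylsilyl)but-3-yn-1-yl]-5-(prop-2-en-1-yl)-1,3-dioxolan-4-one | CC(C)(C)[C@@H]1O[C@](CC=C)(C[C@@H](O)C#C[Si](C)(C)C)C(=O)O1 | intermediate
11 | (2R)-1-[(2R,4R)-2-tert-butyl-5-oxo-4-(prop-2-en-1-yl)-1,3-dioxolan-4-yl]-4-(trimethylsilyl)but-3-yn-2-yl acetate | CC(C)(C)[C@@H]1O[C@](CC=C)(C[C@@H](OC(C)=O)C#C[Si](C)(C)C)C(=O)O1 | intermediate
12 | (2R)-1-[(2R,4R)-2-tert-butyl-5-oxo-4-(prop-2-en-1-yl)-1,3-dioxolan-4-yl]but-3-yn-2-yl acetate | CC(C)(C)[C@@H]1O[C@](CC=C)(C[C@@H](OC(C)=O)C#C)C(=O)O1 | intermediate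
13 | (2R)-1-[(2R,4R)-2-tert-butyl-5-oxo-4-(prop-2-en-1-yl)-1,3-dioxolan-4-yl]but-3-en-2-yl acetate | CC(C)(C)[C@@H]1O[C@](CC=C)(C[C@@H](OC(C)=O)C=C)C(=O)O1 | intermediate
14 | (2R,5R,7R)-2-tert-butyl-4-oxo-1,3-dioxaspiro[4.5]dec-8-en-7-yl acetate | CC(C)(C)[C@@H]1O[C@]2(C[C@@H](OC(C)=O)C=CC2)C(=O)O1 | intermediate
15 | benzyl (1R,3R)-1,3-dihydroxycyclohex-4-ene-1-carboxylate (quinate numbering) | O[C@H]1C=CC[C@](O)(C(=O)OCc2ccccc2)C1 | intermediate
16 | benzyl (1S,3R,4R,5S)-4,5-epoxy-1,3-dihydroxycyclohexane-1-carboxylate (quinate numbering) | O[C@H]1[C@H]2O[C@H]2C[C@](O)(C(=O)OCc3ccccc3)C1 | intermediate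
17 | 3,4,5-tris(benzyloxy)benzoic acid | OC(=O)c1cc(OCc2ccccc2)c(OCc2ccccc2)c(OCc2ccccc2)c1 | starting material
18 | benzyl 5-O-[3,4,5-tris(benzyloxy)benzoyl]quinate | O=C(O[C@@H]1C[C@](O)(C(=O)OCc2ccccc2)C[C@@H](O)[C@H]1O)c1cc(OCc2ccccc2)c(OCc2ccccc2)c(OCc2ccccc2)c1 | intermediate
19 | benzyl 3,4,5-tris-O-[3,4,5-tris(benzyloxy)benzoyl]quinate | O=C(O[C@@H]1C[C@](O)(C(=O)OCc2ccccc2)C[C@@H](OC(=O)c2cc(OCc3ccccc3)c(OCc3ccccc3)c(OCc3ccccc3)c2)[C@H]1OC(=O)c1cc(OCc2ccccc2)c(OCc2ccccc2)c(OCc2ccccc2)c1)c1cc(OCc2ccccc2)c(OCc2ccccc2)c(OCc2ccccc2)c1 | intermediate
20 | 3,4,5-tri-O-galloyl-(−)-quinic acid | O=C(O[C@@H]1C[C@](O)(C(=O)O)C[C@@H](OC(=O)c2cc(O)c(O)c(O)c2)[C@H]1OC(=O)c1cc(O)c(O)c(O)c1)c1cc(O)c(O)c(O)c1 | target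

## Step count and least certain steps

Total step count: 13. Longest linear sequence: 13 steps, from 1 to 20. Acid 17 is used as purchased in steps 11 and 12.

**Step 8 (key step).** The most likely failure is double-bond migration in the allyl arm by ruthenium-hydride species formed as the catalyst decays, followed by closure to a ring-contracted product. A second is unproductive chelation of the alkylidene by the allylic acetate, which slows closure enough for intermolecular metathesis to compete.
Fallback: the ring is closed one oxidation level higher, before C3 is set. Setting out from 6 through its chloride 8, a Stille acylation with tributyl(vinyl)stannane under Pd(PPh3)4 would give the vinyl ketone F1. Ring-closing metathesis of F1 with the same ruthenium catalyst (initiation at the allyl end, closure onto the electron-poor enone) would give the spiro enone F2. Reduction of F2 with catecholborane and (S)-2-methyl-CBS-oxazaborolidine, for which a cyclic enone with its alkene arm as the larger group is a suitable substrate, would give the allylic alcohol F3. On the ring, F3 cannot lactonise, so it goes directly into the conditions of step 9 and rejoins the route at 15.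

**Step 11.** The risk is attack of the carboxylate at C4 instead of C5. The approach to C5 runs syn-axial to the ester group on C1, and a titanium chelate holding O1, O3 and the epoxide oxygen together would favour the other half-chair, whose trans-diaxial mode is C4 opening. Competing opening by isopropoxide is a lesser risk.
Fallback: the carboxyl itself is made the nucleophile, since it can reach only C5. Setting out from 16, hydrogenolysis of the benzyl ester (H2, Pd/C, EtOAc) would give the epoxy acid F4. With a trace of camphorsulfonic acid in CH2Cl2, the axial carboxyl of F4 should open the epoxide at C5 from the lower face (5-exo, trans-diaxial) to give the γ-lactone quinide F5. Benzyl alkoxide, as in step 9, would open the lactone to benzyl quinate F6. Threefold Steglich esterification of the secondary hydroxyls of F6 with 17 (EDC·HCl, DMAP) then rejoins the route at 19.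

**Step 7.** The risk is loss of chemoselectivity near the end of the hydrogenation, with saturation of the new vinyl group or of the allyl group once the alkyne is consumed.
Fallback: the alkyne is avoided altogether. Setting out from 6 through 8, an anhydrous Suzuki–Miyaura acylation with (E)-2-phenylvinylboronic acid (Pd(PPh3)4, Cs2CO3, toluene) would give the styryl ketone F7. Reduction of F7 with catecholborane and (S)-2-methyl-CBS-oxazaborolidine, β-aryl enones being a well-behaved substrate class with the alkenyl group as the larger substituent, would give the allylic alcohol F8. Acetylation would give the acetate F9. Ring-closing metathesis of F9 with the second-generation Grubbs catalyst, now expelling styrene, rejoins the route at 14.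

**Step 3.** The risk is ketene formation from the enolisable acid chloride in the presence of the amine. A second is base-induced β-elimination of the dioxolanone oxygen from the ynone, and a third is oxidative dimerisation of the alkyne.
Fallback: cross-coupling is replaced by nucleophilic acyl substitution. Setting out from 6, coupling with N,O-dimethylhydroxylamine hydrochloride (EDC·HCl, N-methylmorpholine) would give the N-methoxy-N-methylamide F10. Addition of the lithium acetylide of 7 (n-BuLi, THF, −78 → −40 °C) should stop at the chelated tetrahedral stage and rejoin the route at 9 after work-up. The dioxolanone carbonyl, flanked by the quaternary carbon, is expected to be spared at this temperature.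

## Further compounds

F1 | step 8 | (2R,5R)-2-tert-butyl-5-(2-oxobut-3-en-1-yl)-5-(prop-2-en-1-yl)-1,3-dioxolan-4-one | CC(C)(C)[C@@H]1O[C@](CC=C)(CC(=O)C=C)C(=O)O1
F2 | step 8 | (2R,5R)-2-tert-butyl-1,3-dioxaspiro[4.5]dec-8-ene-4,7-dione | CC(C)(C)[C@@H]1O[C@]2(CC(=O)C=CC2)C(=O)O1
F3 | step 8 | (2R,5R,9R)-2-tert-butyl-9-hydroxy-1,3-dioxaspiro[4.5]dec-7-en-4-one | CC(C)(C)[C@@H]1O[C@]2(C[C@@H](O)C=CC2)C(=O)O1
F4 | step 11 | (1S,3R,4R,5S)-4,5-epoxy-1,3-dihydroxycyclohexane-1-carboxylic acid (quinate numbering) | O[C@H]1[C@H]2O[C@H]2C[C@](O)(C(=O)O)C1
F5 | step 11 | (1S,3R,4R,5R)-1,3,4-trihydroxy-6-oxabicyclo[3.2.1]octan-7-one (quinide) | O[C@@H]1C[C@]2(O)C[C@@H](OC2=O)[C@@H]1O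
F6 | step 11 | benzyl (−)-quinate (benzyl 1,3,4,5-tetrahydroxycyclohexane-1-carboxylate; O1, O3, O4 cis, O5 trans) | O[C@@H]1C[C@](O)(C(=O)OCc2ccccc2)C[C@@H](O)[C@H]1O
F7 | step 7 | (2R,5R)-2-tert-butyl-5-[(3E)-2-oxo-4-phenylbut-3-en-1-yl]-5-(prop-2-en-1-yl)-1,3-dioxolan-4-one | CC(C)(C)[C@@H]1O[C@](CC=C)(CC(=O)/C=C/c2ccccc2)C(=O)O1
F8 | step 7 | (2R,5R)-2-tert-butyl-5-[(2R,3E)-2-hydroxy-4-phenylbut-3-en-1-yl]-5-(prop-2-en-1-yl)-1,3-dioxolan-4-one | CC(C)(C)[C@@H]1O[C@](CC=C)(C[C@@H](O)/C=C/c2ccccc2)C(=O)O1
F9 | step 7 | (2R,3E)-1-[(2R,4R)-2-tert-butyl-5-oxo-4-(prop-2-en-1-yl)-1,3-dioxolan-4-yl]-4-phenylbut-3-en-2-yl acetate | CC(C)(C)[C@@H]1O[C@](CC=C)(C[C@@H](OC(C)=O)/C=C/c2ccccc2)C(=O)O1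
F10 | step 3 | 2-[(2R,4R)-2-tert-butyl-5-oxo-4-(prop-2-en-1-yl)-1,3-dioxolan-4-yl]-N-methoxy-N-methylacetamide | CC(C)(C)[C@@H]1O[C@](CC=C)(CC(=O)N(C)OC)C(=O)O1
A1 | alternative 1 | benzyl (5R)-5-(tert-butyldimethylsilyloxy)-3-(trimethylsilyloxy)cyclohexa-1,3-diene-1-carboxylate | CC(C)(C)[Si](C)(C)O[C@@H]1CC(C(=O)OCc2ccccc2)=CC(O[Si](C)(C)C)=C1
A2 | alternative 1 | benzyl 5-(tert-butyldimethylsilyloxy)-3-(trimethylsilyloxy)-1,4-epidioxycyclohex-2-ene-1-carboxylate (peroxide bridge trans to the C5 silyloxy group) | CC(C)(C)[Si](C)(C)O[C@@H]1C[C@]2(OO[C@@H]1C(O[Si](C)(C)C)=C2)C(=O)OCc1ccccc1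
A3 | alternative 2 | (4S,5R)-2,2-dimethyl-5-(2-methylprop-2-en-1-yl)-1,3-dioxolane-4-carbaldehyde | CC1(C)O[C@H](CC(C)=C)[C@@H](C=O)O1
A4 | alternative 2 | 4,5-O-isopropylidene-1-methylenecyclohexane-3,4,5-triol (quinate numbering; C3 hydroxyl axial, cis to O4) | CC1(C)O[C@@H]2CC(=C)C[C@@H](O)[C@H]2O1
A5 | alternative 3 | 1-acetoxycyclohex-3-ene-1-carboxylic acid (racemic) | CC(=O)OC1(C(=O)O)CC=CCC1
A6 | alternative 3 | 1-acetoxy-4-bromo-6-oxabicyclo[3.2.1]octan-7-one (bromine trans to the lactone oxygen) | O2[C@@H]1C[C@](OC(C)=O)(C2=O)CC[C@H]1Br
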